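## Analysis of the target

The target 19 is a 2,3,4-trisubstituted tetrahydrofuran (O1, C2 to C5). C2 carries a 3,4,5-trimethoxyphenyl group, C3 a hydroxymethyl group, C4 a 3,4-dimethoxybenzyl group, and C5 is a bare CH2 bound to O1. The three stereocentres are contiguous, (2R,3S,4S): the C2 aryl group is trans to the C3 hydroxymethyl group, and the C3 hydroxymethyl group is cis to the C4 benzyl group. The sensitive site is the benzylic ether bond C2–O1. Under acid it ionises, and the cation can epimerise, be reduced, or be captured by the electron-rich dimethoxyphenyl ring to give an aryltetralin. The difficulties are the cis arrangement of the two carbon substituents on C3 and C4, the absolute configuration of three adjacent centres, and the presence of two different benzylic carbons of which only one keeps its oxygen. The strategy rests on C5: it is a CH2 between O1 and C4, so it can be delivered from a methoxymethyl ether on the C2 oxygen to C4. For this, C4 is made the α-carbon of a γ-lactone whose carbonyl carbon is the future benzylic CH2 and whose ring oxygen is the future hydroxymethyl oxygen. The lactone ties C3 and C4 into a cis-fused bicycle, which fixes the one relationship that is otherwise hard to set.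

## Retrosynthetic reasoning

The first cut is the bond between the benzylic CH2 on C4 and the dimethoxyphenyl ring of 19. To make this an aryl-to-carbonyl addition, the CH2 is raised to the acyl oxidation level and closed onto the oxygen of the C3 hydroxymethyl group. This gives the cis-fused bicyclic lactone 14 and aryllithium 16, made from bromide 15 by halogen–lithium exchange. No other bond of 19 offers so simple an aryl connection, and the lactone that receives the aryl group is also the template for the C3/C4 cis relationship. In the forward direction 16 has to add once to 14 to give hemiketal 17. Two hydride transfers under a Lewis acid then follow: the first gives furofuran 18, and the second has to break only the C–O bond at the dimethoxybenzylic carbon of 18 and leave the C–O bond next to the trimethoxyphenyl ring intact.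

In 14 the bond C1–C8 (C4–C5 of 19) is cut. C8 is a CH2 on the ring oxygen, so it can come from the acetal carbon of a methoxymethyl ether on the benzylic oxygen of lactone 12. C1 is α to the lactone carbonyl, so it can be the nucleophilic carbon of silyl ketene acetal 13. Cutting here, and not at O7–C8 or C5–C6, keeps both existing stereocentres in a precursor that an aldol reaction supplies directly. Only one stereocentre is left to make, and the ring fusion decides it. The forward reaction has to ionise the acetal to an oxocarbenium ion on the benzylic oxygen without ionising the benzylic C–O bond, and the tethered ketene acetal has to capture that ion.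

Lactone 12 is opened at its acyl–oxygen bond to hydroxy ester 11, and the CH2OH of 11 is traced back to the imide carbonyl of 10. The ester is a tert-butyl ester because a less hindered ester would be attacked by the free benzylic hydroxyl at the aldol stage and would close the wrong five-membered lactone. In the forward direction the borohydride has to reduce only the imide. The ring is then closed with base, because acid would ionise the benzylic acetal or close it onto the neighbouring hydroxyl as a cyclic formal.

The methoxymethyl group of 10 comes from chloride 9 and aldol 8. In 8 the bond between the two stereocentres is cut. A boron-mediated Evans syn-aldol between imide 4 and aldehyde 5 sets both centres in one step; the (R)-configured auxiliary 2 gives the (3R,4R) pair that becomes C3 and C2 of 19. Imide 4 is the N-acylation product of auxiliary 2 with half-ester 1.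

## Alternatives that were turned down

Alternative 1: The disconnection is the O1–C2 bond, made at the stage of the Weinreb amide A1, (2R,3R,4S)-4-(3,4-dimethoxybenzyl)-N-methoxy-N-methyl-2-(3,4,5-trimethoxyphenyl)oxolane-3-carboxamide. It leads back to the open-chain N-alkoxyphthalimide A2, in which C2 is still a benzylic CH2. In the forward key step fac-Ir(ppy)3 under blue light reduces the N–O bond of A2. The O1 alkoxy radical takes a hydrogen from C2 by 1,5-transfer, the benzylic radical is oxidised by the tetravalent iridium complex formed in the first electron transfer, and the regenerated hydroxyl closes on the cation.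

- For it: the ring closes by C–H functionalisation under near-neutral conditions, and all carbons and both aryl groups are in place beforehand. The dimethoxybenzyl CH2 never carries oxygen, so no late, selective removal of a benzylic C–O bond is needed. On this point it is stronger than the chosen route.
- Against it: C2 is created at a free benzylic cation and is controlled only by the C3 substituent. That cation sits in a 1,3-relationship to the dimethoxybenzyl group, whose arene can close a six-membered ring in competition with O1. A2 needs its own asymmetric synthesis of a 2,3-disubstituted chain. The amide must afterwards be reduced to CH2OH, either through an aldehyde that can epimerise at C3 or with a strong hydride.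
- Comparison: the step count would be no lower. The chosen route offers C2 and C3 from one auxiliary-controlled aldol and C4 from a ring fusion, so no stereocentre depends on the fate of a cation.

Alternative 2: The disconnection is the O1–C5 bond, made at the stage of the silyl ether A3, [(3R,4S,5R)-4-{[tert-butyl(dimethyl)silyl]oxymethyl}-5-(3,4,5-trimethoxyphenyl)oxolan-3-yl]methanol. It leads back to the 3-substituted oxetane A4, (1R,2S)-3-{[tert-butyl(dimethyl)silyl]oxy}-2-(oxetan-3-yl)-1-(3,4,5-trimethoxyphenyl)propan-1-ol. In the forward key step a chiral phosphoric acid activates the oxetane, and the C2 hydroxyl opens it at one CH2 in a 5-exo-tet closure. The other CH2 becomes the CH2OH on the new C4 stereocentre.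

- For it: the conditions are catalytic and mildly acidic, so the benzylic ether never meets a strong Lewis acid. The two CH2O arms on C3 and C4 emerge already differentiated. No selective benzylic reduction is needed. On these points it is as strong as or stronger than the chosen route.
- Against it: A4 already holds the C2 and C3 stereocentres, so the two oxetane CH2 groups are diastereotopic. The catalyst must therefore select within a matched or mismatched pair whose inherent bias is not predictable. A4 itself requires an aldol-type construction with an oxetanyl substituent. After the key step the C4 CH2OH still has to be turned into CH2–aryl by activation and sp3–sp2 coupling with an aryl metal derived from 15, at a β-branched primary carbon, followed by desilylation.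
- Comparison: the route would be several steps longer. The chosen route offers the aryl group by a simple carbonyl addition and a C4 configuration that is enforced geometrically, not selected by a catalyst.

Alternative 3: The disconnection is the C2–C3 bond, made at the stage of the bicyclic lactone A5, (1R,4R,5S,8R)-4-(3,4-dimethoxyphenyl)-8-(3,4,5-trimethoxyphenyl)-3,7-dioxabicyclo[3.3.0]octan-2-one, with both aryl groups exo. It leads back to the α-diazo lactone A6, (4S,5R)-3-diazo-5-(3,4-dimethoxyphenyl)-4-{[(3,4,5-trimethoxybenzyl)oxy]methyl}oxolan-2-one. In the forward key step Rh2(OAc)4 or a chiral dirhodium carboxylate generates the carbene at C3, which inserts into the benzylic C–H next to the ether oxygen. The tetrahydrofuran closes cis-fused to the lactone. The lactone is then spent: the benzylic acyl–oxygen bond is hydrogenolysed and the freed carboxyl group is reduced.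

- For it: it is a direct C–C bond formation at an activated C–H bond, and the cis fusion secures the C3/C4 relationship by the same geometric argument as in the chosen route. The dimethoxybenzylic C–O bond to be removed is an ester bond, which is easier to tell apart from the C2–O1 ether than the ether bond of furofuran 18. On this last point it is stronger than the chosen route.
- Against it: C2 is created in the insertion, and its exo or endo outcome is not enforced by the substrate. The carbene can also add to the electron-rich arenes or form an oxonium ylide. Diazo transfer to a lactone needs prior activation. A6 requires its own enantioselective synthesis of a trans-4,5-disubstituted lactone.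
- Comparison: the step count would be equal or higher. The chosen route offers C2 from a reliable aldol and makes only C4 in its key step, where no choice of outcome exists.

Key step: step 6

Remark on the chemistry: half-ester 1 and auxiliary 2 are taken as commercial (1 is otherwise one step from succinic anhydride and tert-butanol). The closed hemiketal and its open hydroxy ketone form are treated as one compound, 17.

## Route

Step 1
Reactants: 1 4-tert-butoxy-4-oxobutanoic acid; 2 (4R)-4-benzyl-1,3-oxazolidin-2-one
Product: 4 tert-butyl 4-[(4R)-4-benzyl-2-oxo-1,3-oxazolidin-3-yl]-4-oxobutanoate, via mixed pivalic anhydride 3 (not isolated)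
Conditions: pivaloyl chloride, Et3N, THF, −20 °C; then 2, LiCl, −20 °C → rt
Reagents that add atoms: none
Why: N-acylation of the oxazolidinone through a mixed anhydride; the nitrogen attacks the unhindered succinyl carbonyl of 3 and not the pivaloyl carbonyl, and the tert-butyl ester is inert to these conditions.

Step 2
Reactants: 4 tert-butyl 4-[(4R)-4-benzyl-2-oxo-1,3-oxazolidin-3-yl]-4-oxobutanoate; 5 3,4,5-trimethoxybenzaldehyde
Product: 8 tert-butyl (3R,4R)-3-{[(4R)-4-benzyl-2-oxo-1,3-oxazolidin-3-yl]carbonyl}-4-hydroxy-4-(3,4,5-trimethoxyphenyl)butanoate, via Z-boron enolate 6 (not isolated), via boron aldolate 7 (not isolated)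
Conditions: Bu2BOTf, iPr2NEt, CH2Cl2, −78 → 0 °C; 5, −78 → 0 °C; pH 7 buffer, MeOH, H2O2, 0 °C
Reagents that add atoms: none
Why: Evans syn-aldol reaction; soft enolisation occurs only at the imide and gives the Z-enolate 6, which reacts through a chair Zimmerman–Traxler transition state with the aryl group equatorial and the auxiliary carbonyl turned away from the enolate oxygen, so that the aldehyde meets the face opposite the benzyl group of the (R)-auxiliary. This should set both new centres as (3R,4R), syn; the tert-butyl ester is too hindered to be attacked by the new hydroxyl.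

Step 3
Reactants: 8 tert-butyl (3R,4R)-3-{[(4R)-4-benzyl-2-oxo-1,3-oxazolidin-3-yl]carbonyl}-4-hydroxy-4-(3,4,5-trimethoxyphenyl)butanoate; 9 chloromethyl methyl ether
Product: 10 tert-butyl (3R,4R)-3-{[(4R)-4-benzyl-2-oxo-1,3-oxazolidin-3-yl]carbonyl}-4-(methoxymethoxy)-4-(3,4,5-trimethoxyphenyl)butanoate
Conditions: 9, iPr2NEt, Bu4NI (cat.), CH2Cl2, 0 → 35 °C
Reagents that add atoms: chloromethyl methyl ether 9, COCCl
Why: O-alkylation of the secondary alcohol with an α-chloro ether under a hindered amine base (acetal formation); the base is too weak to trigger retro-aldol cleavage or epimerisation, and no stereocentre is touched.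

Step 4
Reactants: 10 tert-butyl (3R,4R)-3-{[(4R)-4-benzyl-2-oxo-1,3-oxazolidin-3-yl]carbonyl}-4-(methoxymethoxy)-4-(3,4,5-trimethoxyphenyl)butanoate
Product: 11 tert-butyl (3S,4R)-3-(hydroxymethyl)-4-(methoxymethoxy)-4-(3,4,5-trimethoxyphenyl)butanoate
Conditions: LiBH4, MeOH (2 equiv), THF, 0 °C
Reagents that add atoms: none
Why: Reductive cleavage of an N-acyl oxazolidinone; hydride attacks the exocyclic imide carbonyl, the auxiliary leaves and the aldehyde is reduced further, while the tert-butyl ester and the acetal do not react at 0 °C. The change of descriptor at C3 is formal only.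

Step 5
Reactants: 11 tert-butyl (3S,4R)-3-(hydroxymethyl)-4-(methoxymethoxy)-4-(3,4,5-trimethoxyphenyl)butanoate
Product: 12 (4S)-4-[(R)-(methoxymethoxy)(3,4,5-trimethoxyphenyl)methyl]oxolan-2-one
Conditions: KOtBu (0.1 equiv), THF, 0 °C → rt
Reagents that add atoms: none
Why: Base-catalysed intramolecular transesterification (lactonisation, 5-exo-trig); the primary alkoxide attacks the ester carbonyl and the tert-butoxy group is expelled. Base is used because acid would ionise the benzylic acetal or close it onto the neighbouring hydroxyl; the lactone has no stereocentre α to the carbonyl, so nothing can epimerise.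

Step 6
Reactants: 12 (4S)-4-[(R)-(methoxymethoxy)(3,4,5-trimethoxyphenyl)methyl]oxolan-2-one
Product: 14 (1S,5S,6R)-6-(3,4,5-trimethoxyphenyl)-3,7-dioxabicyclo[3.3.0]octan-2-one, via silyl ketene acetal 13 (not isolated)
Conditions: LiN(iPr)2, Me3SiCl, THF, −78 °C; volatiles removed, pentane, filtration; CH2Cl2, Me3SiOTf (0.2 equiv), 2,6-di-tert-butyl-4-methylpyridine (0.1 equiv), −78 → −40 °C
Reagents that add atoms: none
Why: LiN(iPr)2 removes an α-hydrogen of lactone 12 and Me3SiCl traps the enolate on oxygen as silyl ketene acetal 13; after the solvent change, catalytic Me3SiOTf silylates the methoxy oxygen of the methoxymethyl group, Me3SiOMe leaves, and an oxocarbenium ion CH2=O+ remains on the benzylic oxygen. The α-carbon of 13 adds to this CH2, and the silyloxycarbenium ion that results passes its silyl group on to the next acetal, so the step is an intramolecular Mukaiyama-type addition of a silyl ketene acetal to an acetal-derived oxocarbenium ion. The tetrahydrofuran closes in a 5-(enolexo)-endo-trig mode: the enol double bond stays outside the new ring and the C=O+ bond ends inside it, which is usual for oxocarbenium closures onto an unhindered CH2 terminus. The only new stereocentre, C1 of 14 (C4 of the target), is controlled by the ring fusion: the tether hangs from C4 of the dihydrofuran and can reach C3 only on its own face, and a trans-fused bicyclo[3.3.0]octane is not accessible, so the cis fusion is the only outcome and the (R)-configured benzylic carbon carries its aryl group exo. The step needs ionisation at the acetal carbon with loss of the methoxy group, not at the benzylic carbon and not with loss of the secondary alkoxide; the more basic and less hindered methoxy oxygen, the only moderate cation-stabilising power of the 3,4,5-trimethoxyphenyl ring and the low temperature should secure this. It also needs the ketene acetal to survive until the cation forms, which is why it is freed from amine salts, buffered by a hindered pyridine and exposed only to a catalytic amount of the silyl triflate; intramolecular capture should then outrun intermolecular alkoxymethylation.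

Step 7
Reactants: 14 (1S,5S,6R)-6-(3,4,5-trimethoxyphenyl)-3,7-dioxabicyclo[3.3.0]octan-2-one; 15 4-bromo-1,2-dimethoxybenzene
Product: 17 (1S,5S,6R)-2-(3,4-dimethoxyphenyl)-6-(3,4,5-trimethoxyphenyl)-3,7-dioxabicyclo[3.3.0]octan-2-ol (hemiketal; both configurations at C2; in equilibrium with its open hydroxy ketone form), via 3,4-dimethoxyphenyllithium 16 (not isolated)
Conditions: 15, n-BuLi, THF, −78 °C; then 14, −78 °C; AcOH, −78 °C
Reagents that add atoms: none
Why: Bromine–lithium exchange followed by 1,2-addition of the aryllithium to the lactone carbonyl; the lithium hemiketalate persists at −78 °C, so a second addition is not expected, and the cold acidic quench limits epimerisation next to the ketone of the open form. The three ring stereocentres are not involved.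

Step 8
Reactants: 17 (1S,5S,6R)-2-(3,4-dimethoxyphenyl)-6-(3,4,5-trimethoxyphenyl)-3,7-dioxabicyclo[3.3.0]octan-2-ol
Product: 19 [(2R,3S,4S)-4-(3,4-dimethoxybenzyl)-2-(3,4,5-trimethoxyphenyl)oxolan-3-yl]methanol, via endo-aryl furofuran 18 (not isolated)
Conditions: Et3SiH (6 equiv), BF3·OEt2 (3 equiv), CH2Cl2, −78 °C, then −20 → 0 °C; aq. NaHCO3
Reagents that add atoms: none
Why: Two ionic hydrogenations in sequence: BF3 ionises the hemiketal to an aryl-stabilised cyclic oxocarbenium ion, which takes hydride from Et3SiH on the convex face and gives 18 with the dimethoxyphenyl group endo; on warming, the C2–O3 bond of 18 ionises and the open benzylic cation is reduced to the CH2 of 19, the primary oxygen being released on work-up. The C2–O3 bond should ionise first because its aryl group is the better donor and sits endo, so that strain is released, whereas the 3,4,5-trimethoxyphenyl group is exo and its para-methoxy group is twisted out of conjugation by its two neighbours. No stereocentre of 19 is touched.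

## Compound list

1 | 4-tert-butoxy-4-oxobutanoic acid (mono-tert-butyl succinate) | CC(C)(C)OC(=O)CCC(=O)O | starting material
2 | (4R)-4-benzyl-1,3-oxazolidin-2-one | O=C1N[C@H](Cc2ccccc2)CO1 | starting material
3 | 4-tert-butoxy-4-oxobutanoic 2,2-dimethylpropanoic anhydride | CC(C)(C)OC(=O)CCC(=O)OC(=O)C(C)(C)C | intermediate (not isolated)
4 | tert-butyl 4-[(4R)-4-benzyl-2-oxo-1,3-oxazolidin-3-yl]-4-oxobutanoate | CC(C)(C)OC(=O)CCC(=O)N1[C@H](Cc2ccccc2)COC1=O | intermediate
5 | 3,4,5-trimethoxybenzaldehyde | COc1cc(C=O)cc(OC)c1OC | starting material
6 | tert-butyl (3Z)-4-[(4R)-4-benzyl-2-oxo-1,3-oxazolidin-3-yl]-4-[(dibutylboranyl)oxy]but-3-enoate | CCCCB(CCCC)O/C(=C\CC(=O)OC(C)(C)C)N1[C@H](Cc2ccccc2)COC1=O | intermediate (not isolated)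
7 | O-dibutylboranyl derivative of 8 (boron aldolate) | CCCCB(CCCC)O[C@@H](c1cc(OC)c(OC)c(OC)c1)[C@H](C(=O)N1[C@H](Cc2ccccc2)COC1=O)CC(=O)OC(C)(C)C | intermediate (not isolated)
8 | tert-butyl (3R,4R)-3-{[(4R)-4-benzyl-2-oxo-1,3-oxazolidin-3-yl]carbonyl}-4-hydroxy-4-(3,4,5-trimethoxyphenyl)butanoate | O[C@@H](c1cc(OC)c(OC)c(OC)c1)[C@H](C(=O)N1[C@H](Cc2ccccc2)COC1=O)CC(=O)OC(C)(C)C | intermediate
9 | chloromethyl methyl ether | COCCl | starting material
10 | tert-butyl (3R,4R)-3-{[(4R)-4-benzyl-2-oxo-1,3-oxazolidin-3-yl]carbonyl}-4-(methoxymethoxy)-4-(3,4,5-trimethoxyphenyl)butanoate | COCO[C@@H](c1cc(OC)c(OC)c(OC)c1)[C@H](C(=O)N1[C@H](Cc2ccccc2)COC1=O)CC(=O)OC(C)(C)C | intermediate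
11 | tert-butyl (3S,4R)-3-(hydroxymethyl)-4-(methoxymethoxy)-4-(3,4,5-trimethoxyphenyl)butanoate | COCO[C@@H](c1cc(OC)c(OC)c(OC)c1)[C@H](CO)CC(=O)OC(C)(C)C | intermediate
12 | (4S)-4-[(R)-(methoxymethoxy)(3,4,5-trimethoxyphenyl)methyl]oxolan-2-one | COCO[C@@H](c1cc(OC)c(OC)c(OC)c1)[C@@H]1COC(=O)C1 | intermediate
13 | trimethyl({(4S)-4-[(R)-(methoxymethoxy)(3,4,5-trimethoxyphenyl)methyl]-4,5-dihydrofuran-2-yl}oxy)silane | COCO[C@@H](c1cc(OC)c(OC)c(OC)c1)[C@@H]1COC(O[Si](C)(C)C)=C1 | intermediate (not isolated)
14 | (1S,5S,6R)-6-(3,4,5-trimethoxyphenyl)-3,7-dioxabicyclo[3.3.0]octan-2-one (aryl exo) | O=C1OC[C@H]2[C@H](c3cc(OC)c(OC)c(OC)c3)OC[C@@H]12 | intermediate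
15 | 4-bromo-1,2-dimethoxybenzene | COc1ccc(Br)cc1OC | starting material
16 | (3,4-dimethoxyphenyl)lithium | [Li]c1ccc(OC)c(OC)c1 | intermediate (not isolated)
17 | (1S,5S,6R)-2-(3,4-dimethoxyphenyl)-6-(3,4,5-trimethoxyphenyl)-3,7-dioxabicyclo[3.3.0]octan-2-ol (both configurations at C2) | COc1ccc(C2(O)OC[C@H]3[C@H](c4cc(OC)c(OC)c(OC)c4)OC[C@@H]23)cc1OC | intermediate
18 | (1S,2S,5S,6R)-2-(3,4-dimethoxyphenyl)-6-(3,4,5-trimethoxyphenyl)-3,7-dioxabicyclo[3.3.0]octane (2-aryl endo, 6-aryl exo) | COc1ccc([C@H]2OC[C@H]3[C@H](c4cc(OC)c(OC)c(OC)c4)OC[C@@H]23)cc1OC | intermediate (not isolated)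
19 | [(2R,3S,4S)-4-(3,4-dimethoxybenzyl)-2-(3,4,5-trimethoxyphenyl)oxolan-3-yl]methanol | COc1ccc(C[C@@H]2CO[C@@H](c3cc(OC)c(OC)c(OC)c3)[C@@H]2CO)cc1OC | target

## Step count and least certain steps

Total: 8 steps. Longest linear sequence: 8 steps (1 → 19).

**Step 6 (key step).** Three things are most likely to go wrong. The ketene acetal may lose its silyl group to adventitious acid before the cation forms. The acetal may ionise in the wrong sense, with loss of the secondary alkoxide. The benzylic C–O bond may ionise. Each of these ends in loss of the tether or in intermolecular alkoxymethylation instead of ring closure.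

Fallback, from 12 to 19: the one-carbon tether is given up and C4–C5 is taken from the lactone itself.
- The lithium enolate of 12 (LiN(SiMe3)2, THF, −78 °C) is alkylated with 3,4-dimethoxybenzyl bromide on the face opposite the C4 substituent. This gives (3S,4S)-3-(3,4-dimethoxybenzyl)-4-[(R)-(methoxymethoxy)(3,4,5-trimethoxyphenyl)methyl]oxolan-2-one F1.
- LiAlH4 in THF opens the lactone to (2S,3S)-2-(3,4-dimethoxybenzyl)-3-[(R)-(methoxymethoxy)(3,4,5-trimethoxyphenyl)methyl]butane-1,4-diol F2.
- Brief treatment with camphorsulfonic acid in CH2Cl2 ionises the benzylic acetal. Only the hydroxyl on the former lactone carbonyl carbon can close a five-membered ring onto the cation, which gives 19.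

The trans relationship in F1 corresponds to the 3,4-cis relationship of 19. The price is that C2 is re-formed at a cation; it is held trans to C3 only by substrate control, and the acid must be kept mild and the reaction time short.

**Step 8.** The two benzylic C–O bonds may not be discriminated well enough. The reaction may stall at 18 at low temperature. At higher temperature C2–O1 may ionise, followed by over-reduction, epimerisation or Friedel–Crafts closure by the dimethoxyphenyl ring.

Fallback, from 17 to 19: the oxygen that would close the furofuran is masked, so that only a free secondary carbinol has to be reduced.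
- NaBH4 in EtOH reduces 17 through its open form to (3,4-dimethoxyphenyl)[(3S,4S,5R)-4-(hydroxymethyl)-5-(3,4,5-trimethoxyphenyl)oxolan-3-yl]methanol F3 (both carbinol epimers).
- Pivaloyl chloride and pyridine at 0 °C acylate the primary hydroxyl to {(2R,3S,4S)-4-[(3,4-dimethoxyphenyl)(hydroxy)methyl]-2-(3,4,5-trimethoxyphenyl)oxolan-3-yl}methyl 2,2-dimethylpropanoate F4.
- Et3SiH and CF3CO2H in CH2Cl2 at −78 °C remove the benzylic hydroxyl and give [(2R,3S,4S)-4-(3,4-dimethoxybenzyl)-2-(3,4,5-trimethoxyphenyl)oxolan-3-yl]methyl 2,2-dimethylpropanoate F5. At this temperature the ring ether should not ionise, and the acylated oxygen cannot form a furofuran.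
- NaOMe in MeOH gives 19.

**Step 7.** A second aryl addition may occur if the tetrahedral intermediate collapses, or the open hydroxy ketone may epimerise next to its carbonyl under the basic conditions.

Fallback, from 14 to 17: the lactone is opened with Me3Al and N,O-dimethylhydroxylamine hydrochloride in CH2Cl2 to (3S,4S,5R)-4-(hydroxymethyl)-N-methoxy-N-methyl-5-(3,4,5-trimethoxyphenyl)oxolane-3-carboxamide F6. This is treated at −78 °C with 2.2 equivalents of 16. The first equivalent deprotonates the hydroxyl, and the second adds to give a chelated intermediate that cannot add again and releases 17 only on quenching.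

**Step 5.** Acyl transfer may be slow because the tert-butoxy group is a poor leaving group, and longer exposure to base may cause self-condensation of the lactone.

Fallback, from 11 to 12: acyl transfer is replaced by a redox sequence. iBu2AlH in CH2Cl2 at −78 °C reduces the ester to the aldehyde oxidation level, which closes to the lactol (4S)-4-[(R)-(methoxymethoxy)(3,4,5-trimethoxyphenyl)methyl]oxolan-2-ol F7 (both anomers). Oxidation with TEMPO (cat.) and PhI(OAc)2 in CH2Cl2 then gives 12.

## Further compounds

F1 | step 6 | (3S,4S)-3-(3,4-dimethoxybenzyl)-4-[(R)-(methoxymethoxy)(3,4,5-trimethoxyphenyl)methyl]oxolan-2-one | COCO[C@@H](c1cc(OC)c(OC)c(OC)c1)[C@@H]2COC(=O)[C@H]2Cc3ccc(OC)c(OC)c3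
F2 | step 6 | (2S,3S)-2-(3,4-dimethoxybenzyl)-3-[(R)-(methoxymethoxy)(3,4,5-trimethoxyphenyl)methyl]butane-1,4-diol | COCO[C@@H](c1cc(OC)c(OC)c(OC)c1)[C@H](CO)[C@@H](CO)Cc1ccc(OC)c(OC)c1
F3 | step 8 | (3,4-dimethoxyphenyl)[(3S,4S,5R)-4-(hydroxymethyl)-5-(3,4,5-trimethoxyphenyl)oxolan-3-yl]methanol (both carbinol epimers) | COc1ccc(C(O)[C@@H]2CO[C@@H](c3cc(OC)c(OC)c(OC)c3)[C@@H]2CO)cc1OC
F4 | step 8 | {(2R,3S,4S)-4-[(3,4-dimethoxyphenyl)(hydroxy)methyl]-2-(3,4,5-trimethoxyphenyl)oxolan-3-yl}methyl 2,2-dimethylpropanoate | COc1ccc(C(O)[C@@H]2CO[C@@H](c3cc(OC)c(OC)c(OC)c3)[C@@H]2COC(=O)C(C)(C)C)cc1OC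
F5 | step 8 | [(2R,3S,4S)-4-(3,4-dimethoxybenzyl)-2-(3,4,5-trimethoxyphenyl)oxolan-3-yl]methyl 2,2-dimethylpropanoate | COc1ccc(C[C@@H]2CO[C@@H](c3cc(OC)c(OC)c(OC)c3)[C@@H]2COC(=O)C(C)(C)C)cc1OC
F6 | step 7 | (3S,4S,5R)-4-(hydroxymethyl)-N-methoxy-N-methyl-5-(3,4,5-trimethoxyphenyl)oxolane-3-carboxamide | CON(C)C(=O)[C@@H]1CO[C@@H](c2cc(OC)c(OC)c(OC)c2)[C@@H]1CO
F7 | step 5 | (4S)-4-[(R)-(methoxymethoxy)(3,4,5-trimethoxyphenyl)methyl]oxolan-2-ol (both anomers) | COCO[C@@H](c1cc(OC)c(OC)c(OC)c1)[C@@H]1COC(O)C1
A1 | alternative 1 | (2R,3R,4S)-4-(3,4-dimethoxybenzyl)-N-methoxy-N-methyl-2-(3,4,5-trimethoxyphenyl)oxolane-3-carboxamide | COc1ccc(C[C@@H]2CO[C@@H](c3cc(OC)c(OC)c(OC)c3)[C@@H]2C(=O)N(C)OC)cc1OC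
A2 | alternative 1 | (2S,3S)-4-(3,4-dimethoxyphenyl)-3-{[(1,3-dioxoisoindolin-2-yl)oxy]methyl}-N-methoxy-N-methyl-2-(3,4,5-trimethoxybenzyl)butanamide | COc1ccc(C[C@H](CON2C(=O)c3ccccc3C2=O)[C@H](Cc2cc(OC)c(OC)c(OC)c2)C(=O)N(C)OC)cc1OC
A3 | alternative 2 | [(3R,4S,5R)-4-{[tert-butyl(dimethyl)silyl]oxymethyl}-5-(3,4,5-trimethoxyphenyl)oxolan-3-yl]methanol | OC[C@@H]1CO[C@@H](c2cc(OC)c(OC)c(OC)c2)[C@@H]1CO[Si](C)(C)C(C)(C)C
A4 | alternative 2 | (1R,2S)-3-{[tert-butyl(dimethyl)silyl]oxy}-2-(oxetan-3-yl)-1-(3,4,5-trimethoxyphenyl)propan-1-ol | O[C@@H](c1cc(OC)c(OC)c(OC)c1)[C@H](CO[Si](C)(C)C(C)(C)C)C1COC1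
A5 | alternative 3 | (1R,4R,5S,8R)-4-(3,4-dimethoxyphenyl)-8-(3,4,5-trimethoxyphenyl)-3,7-dioxabicyclo[3.3.0]octan-2-one | O=C1O[C@@H](c2ccc(OC)c(OC)c2)[C@@H]2CO[C@@H](c3cc(OC)c(OC)c(OC)c3)[C@H]12
A6 | alternative 3 | (4S,5R)-3-diazo-5-(3,4-dimethoxyphenyl)-4-{[(3,4,5-trimethoxybenzyl)oxy]methyl}oxolan-2-one | O=C1O[C@@H](c2ccc(OC)c(OC)c2)[C@H](COCc2cc(OC)c(OC)c(OC)c2)C1=[N+]=[N-]
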